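**Retrosynthetic overview**
1. Last bond C6–CH3: stereoselective C-methylation of the peroxycarbenium ion from the bicyclic methoxy peroxyketal 24 (new step; sets the quaternary peroxy carbon C6).
2. 24 from keto-butenolide 22 by perketalisation (H2O2/MeOH) and intramolecular oxa-Michael addition. Ring order: butenolide first, 1,2-dioxane second; the cis ring fusion and C3 follow from C4.
3. 22 from acid chloride 20 and alkylzinc 21 by Pd-catalysed acylative Negishi coupling (C6–C7 bond, fragment union).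
4. Acid 8 (C4 centre) from (S)-2-methylglycidol: vinyl-cuprate opening, oxidation, ketene-ylide butenolide annulation, ozonolysis, Pinnick oxidation.
5. 21 (C8 centre, E-alkene) from but-3-yn-1-ol and benzyl chloride (Zr carboalumination/Pd benzylation) and (R)-3-bromo-2-methylpropan-1-ol (Cu-catalysed sp3–sp3 coupling).

Assumption: plakortolide numbering is used in the text (C1 lactone C=O, C3/C4 ring fusion, C6 peroxy quaternary carbon, C8 side-chain methine), and (S)-2-methylglycidol and (R)-3-bromo-2-methylpropan-1-ol are bought as enantiopure building blocks.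

**Route**

Step 1
Reactants: 1 (S)-2-methylglycidol
Product: 2 (2R)-2-methylpent-4-ene-1,2-diol
Conditions: CH2=CHMgBr (3 equiv), CuI (10 mol %), THF, −40 → 0 °C
Reagents that add atoms: vinylmagnesium bromide, C=C[Mg]Br
Why: Copper-catalysed Grignard opening of the 2,2-disubstituted epoxide is an SN2 attack at the unsubstituted CH2 terminus, so the quaternary carbinol centre (future C4, R) is carried over unchanged from the epoxide.

Step 2
Reactants: 2 (2R)-2-methylpent-4-ene-1,2-diol
Product: 3 (2R)-2-hydroxy-2-methylpent-4-enal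
Conditions: SO3·pyridine, DMSO, i-Pr2NEt, CH2Cl2, 0 °C
Reagents that add atoms: none
Why: Parikh–Doering oxidation touches only the primary alcohol (the tertiary one cannot be oxidised) and does not cleave the 1,2-diol.

Step 3
Reactants: 3 (2R)-2-hydroxy-2-methylpent-4-enal
Product: 5 (5R)-5-methyl-5-(prop-2-en-1-yl)furan-2(5H)-one, via ester ylide 4 (not isolated)
Conditions: Ph3P=C=C=O (1.2 equiv), toluene, 80 °C
Reagents that add atoms: (triphenylphosphoranylidene)ketene, O=C=C=P(c1ccccc1)(c1ccccc1)c1ccccc1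
Why: The tertiary alcohol adds to the ketene ylide (Bestmann ylide) and the resulting ester ylide closes by intramolecular Wittig reaction on the neighbouring aldehyde, the ring enforcing the Z-alkene of the butenolide.

Step 4
Reactants: 5 (5R)-5-methyl-5-(prop-2-en-1-yl)furan-2(5H)-one
Product: 7 [(2R)-2-methyl-5-oxo-2,5-dihydrofuran-2-yl]acetaldehyde, via ozonide 6 (not isolated)
Conditions: O3, CH2Cl2, −78 °C (Sudan III end point); PPh3, −78 °C → rt
Reagents that add atoms: ozone, [O-][O+]=O
Why: Ozonolysis to a dye end point cleaves the electron-rich terminal alkene much faster than the electron-poor butenolide C=C, and PPh3 reduces the ozonide to the aldehyde.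

Step 5
Reactants: 7 [(2R)-2-methyl-5-oxo-2,5-dihydrofuran-2-yl]acetaldehyde
Product: 8 [(2R)-2-methyl-5-oxo-2,5-dihydrofuran-2-yl]acetic acid
Conditions: NaClO2, NaH2PO4, 2-methyl-2-butene, t-BuOH/H2O, 0 °C → rt
Reagents that add atoms: sodium chlorite, [Na+].[O-]Cl=O
Why: Pinnick oxidation converts the aldehyde to the acid at pH 4 without touching the butenolide or provoking β-elimination of the lactone oxygen.

Step 6
Reactants: 9 but-3-yn-1-ol; 10 benzyl chloride
Product: 12 (3E)-3-methyl-5-phenylpent-3-en-1-ol, via alkenylalane 11 (not isolated)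
Conditions: AlMe3 (3 equiv), Cp2ZrCl2 (20 mol %), CH2Cl2, 0 °C → rt; concentrate; 10, Pd(PPh3)4 (5 mol %), THF, rt; dil. HCl
Reagents that add atoms: trimethylaluminium, C[Al](C)C
Why: Zirconium-catalysed carboalumination (Negishi) adds Me and Al syn across the terminal alkyne with methyl on the internal carbon, and the Pd-catalysed cross-coupling of the alkenylalane with benzyl chloride proceeds with retention, fixing the E-trisubstituted alkene.

Step 7
Reactants: 12 (3E)-3-methyl-5-phenylpent-3-en-1-ol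
Product: 13 (3E)-3-methyl-5-phenylpent-3-en-1-yl 4-methylbenzenesulfonate
Conditions: TsCl, Et3N, DMAP (cat.), CH2Cl2, 0 °C → rt
Reagents that add atoms: p-toluenesulfonyl chloride, Cc1ccc(cc1)S(Cl)(=O)=O
Why: Standard sulfonylation of the unhindered primary alcohol gives the electrophile for the alkyl–alkyl coupling.

Step 8
Reactants: 14 (2R)-3-bromo-2-methylpropan-1-ol
Product: 15 [(2R)-3-bromo-2-methylpropoxy](tert-butyl)dimethylsilane
Conditions: TBSCl, imidazole, CH2Cl2, rt
Reagents that add atoms: tert-butyldimethylsilyl chloride, CC(C)(C)[Si](C)(C)Cl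
Why: Silylation masks the hydroxyl so that the bromide can be turned into a Grignard reagent; the stereocentre (future C8) is not involved.

Step 9
Reactants: 15 [(2R)-3-bromo-2-methylpropoxy](tert-butyl)dimethylsilane; 13 (3E)-3-methyl-5-phenylpent-3-en-1-yl 4-methylbenzenesulfonate
Product: 17 tert-butyl{[(2S,6E)-2,6-dimethyl-8-phenyloct-6-en-1-yl]oxy}dimethylsilane, via Grignard reagent 16 (not isolated)
Conditions: Mg, THF, 40 °C; then 13, Li2CuCl4 (5 mol %), THF, −40 → 0 °C
Reagents that add atoms: magnesium, [Mg] (Mg of 16)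
Why: Copper-catalysed sp3–sp3 coupling of a primary Grignard reagent with a primary tosylate (Kochi–Schlosser type) forms C9–C10 without touching the β-stereocentre (the descriptor changes from R to S only through CIP priorities).

Step 10
Reactants: 17 tert-butyl{[(2S,6E)-2,6-dimethyl-8-phenyloct-6-en-1-yl]oxy}dimethylsilane
Product: 18 (2S,6E)-2,6-dimethyl-8-phenyloct-6-en-1-ol
Conditions: TBAF, THF, rt
Reagents that add atoms: none
Why: Fluoride desilylation is neutral toward the skipped aryl–alkene unit.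

Step 11
Reactants: 18 (2S,6E)-2,6-dimethyl-8-phenyloct-6-en-1-ol
Product: 19 [(2E,7S)-8-iodo-3,7-dimethyloct-2-en-1-yl]benzene
Conditions: I2, PPh3, imidazole, CH2Cl2, 0 °C → rt
Reagents that add atoms: iodine, II
Why: Appel-type iodination (Garegg–Samuelsson) displaces the activated primary oxygen by iodide without affecting the adjacent stereocentre.

Step 12
Reactants: 8 [(2R)-2-methyl-5-oxo-2,5-dihydrofuran-2-yl]acetic acid; 19 [(2E,7S)-8-iodo-3,7-dimethyloct-2-en-1-yl]benzene
Product: 22 (5R)-5-[(4S,8E)-4,8-dimethyl-2-oxo-10-phenyldec-8-en-1-yl]-5-methylfuran-2(5H)-one, via acid chloride 20 (not isolated), via alkylzinc iodide 21 (not isolated)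
Conditions: 8, (COCl)2, DMF (cat.), CH2Cl2, 0 °C → rt, evaporate; 19, Zn dust (TMSCl-activated), LiCl, THF, 40 °C; combine, Pd(PPh3)4 (5 mol %), THF, 0 °C → rt
Reagents that add atoms: oxalyl chloride, O=C(Cl)C(Cl)=O (Cl of 20); zinc, [Zn] (Zn of 21)
Why: Pd-catalysed acylative Negishi cross-coupling (oxidative addition into C–Cl, transmetalation from the alkylzinc, reductive elimination) forms the C6–C7 ketone bond without over-addition, under non-basic conditions that spare the butenolide and the β-acyloxy ketone.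

Step 13
Reactants: 22 (5R)-5-[(4S,8E)-4,8-dimethyl-2-oxo-10-phenyldec-8-en-1-yl]-5-methylfuran-2(5H)-one
Product: 23 (5R)-5-[(4S,8E)-2-hydroperoxy-2-methoxy-4,8-dimethyl-10-phenyldec-8-en-1-yl]-5-methylfuran-2(5H)-one (both C2' epimers)
Conditions: urea·H2O2 (10 equiv), Sc(OTf)3 (10 mol %), MeOH, rt
Reagents that add atoms: hydrogen peroxide (delivered as urea–hydrogen peroxide), OO; methanol, CO
Why: Lewis-acid-catalysed perketalisation turns the ketone, through its methyl oxocarbenium ion, into the α-methoxy hydroperoxide; the C6 epimer mixture is irrelevant because C6 is re-ionised in step 15.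

Step 14
Reactants: 23 (5R)-5-[(4S,8E)-2-hydroperoxy-2-methoxy-4,8-dimethyl-10-phenyldec-8-en-1-yl]-5-methylfuran-2(5H)-one (both C2' epimers)
Product: 24 (4aR,7aR)-3-methoxy-4a-methyl-3-[(2S,6E)-2,6-dimethyl-8-phenyloct-6-en-1-yl]-3,4,4a,7a-tetrahydrofuro[3,2-c][1,2]dioxin-6(7H)-one (both C3 epimers)
Conditions: Et2NH (0.3 equiv), CF3CH2OH, rt
Reagents that add atoms: none
Why: Amine-promoted intramolecular oxa-Michael addition (6-exo-trig) of the hydroperoxide to the butenolide β-carbon closes the 1,2-dioxane, and the tether through C5 can only deliver oxygen to the face syn to it, so the cis ring fusion and the C3 centre (7aR) follow from C4.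

Step 15
Reactants: 24 (4aR,7aR)-3-methoxy-4a-methyl-3-[(2S,6E)-2,6-dimethyl-8-phenyloct-6-en-1-yl]-3,4,4a,7a-tetrahydrofuro[3,2-c][1,2]dioxin-6(7H)-one (both C3 epimers)
Product: 26 plakortolide G, via peroxycarbenium triflate 25 (not isolated)
Conditions: TMSOTf (1.5 equiv), Me2Zn (3 equiv, toluene), CH2Cl2, −78 → −40 °C; pH 7 buffer
Reagents that add atoms: dimethylzinc, C[Zn]C; trimethylsilyl trifluoromethanesulfonate, C[Si](C)(C)OS(=O)(=O)C(F)(F)F (triflate of 25)
Why: Proposed new method: TMSOTf silylates the more Lewis-basic exocyclic methoxy oxygen of either epimer of 24 and ionises it to one peroxycarbenium ion, whose favoured half-chair has the C4 lactone oxygen pseudoaxial and the C4 methyl and C3 CH2 pseudoequatorial; Me2Zn then transfers methyl along the axial, chair-like trajectory syn to that pseudoaxial oxygen (cis to the lactone O), which should set C6 as R stereoconvergently; the closest known reaction types are Lewis-acid-mediated allylation of monocyclic peroxyketals through peroxycarbenium ions and TMSOTf-promoted dialkylzinc alkylation of cyclic α-acetoxy ethers, whereas C-alkylation of a peroxycarbenium ion by an organozinc has not been shown.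

**Compound list**
1 | (S)-2-methylglycidol, [(2S)-2-methyloxiran-2-yl]methanol | C[C@]1(CO)CO1 | starting material
2 | (2R)-2-methylpent-4-ene-1,2-diol | C[C@](O)(CO)CC=C | intermediate
3 | (2R)-2-hydroxy-2-methylpent-4-enal | C[C@](O)(C=O)CC=C | intermediate
4 | ester ylide, (2R)-2-methyl-1-oxopent-4-en-2-yl (triphenyl-λ5-phosphanylidene)acetate | C[C@](OC(=O)C=P(c1ccccc1)(c1ccccc1)c1ccccc1)(C=O)CC=C | intermediate (not isolated)
5 | (5R)-5-methyl-5-(prop-2-en-1-yl)furan-2(5H)-one | C[C@]1(CC=C)OC(=O)C=C1 | intermediate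
6 | ozonide, (5R)-5-methyl-5-(1,2,4-trioxolan-3-ylmethyl)furan-2(5H)-one (both trioxolane epimers) | C[C@]1(CC2OCOO2)OC(=O)C=C1 | intermediate (not isolated)
7 | [(2R)-2-methyl-5-oxo-2,5-dihydrofuran-2-yl]acetaldehyde | C[C@]1(CC=O)OC(=O)C=C1 | intermediate
8 | [(2R)-2-methyl-5-oxo-2,5-dihydrofuran-2-yl]acetic acid | C[C@]1(CC(=O)O)OC(=O)C=C1 | intermediate
9 | but-3-yn-1-ol | C#CCCO | starting material
10 | benzyl chloride | ClCc1ccccc1 | starting material
11 | alkenylalane, dimethylaluminium (3E)-4-(dimethylalumanyl)-3-methylbut-3-en-1-olate | C[Al](C)/C=C(\C)CCO[Al](C)C | intermediate (not isolated)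
12 | (3E)-3-methyl-5-phenylpent-3-en-1-ol | OCC/C(C)=C/Cc1ccccc1 | intermediate
13 | (3E)-3-methyl-5-phenylpent-3-en-1-yl 4-methylbenzenesulfonate | Cc1ccc(cc1)S(=O)(=O)OCC/C(C)=C/Cc1ccccc1 | intermediate
14 | (2R)-3-bromo-2-methylpropan-1-ol | OC[C@@H](C)CBr | starting material
15 | [(2R)-3-bromo-2-methylpropoxy](tert-butyl)dimethylsilane | C[C@H](CO[Si](C)(C)C(C)(C)C)CBr | intermediate
16 | Grignard reagent, {(2R)-3-[(tert-butyldimethylsilyl)oxy]-2-methylpropyl}magnesium bromide | C[C@H](CO[Si](C)(C)C(C)(C)C)C[Mg]Br | intermediate (not isolated)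
17 | tert-butyl{[(2S,6E)-2,6-dimethyl-8-phenyloct-6-en-1-yl]oxy}dimethylsilane | C[C@H](CO[Si](C)(C)C(C)(C)C)CCC/C(C)=C/Cc1ccccc1 | intermediate
18 | (2S,6E)-2,6-dimethyl-8-phenyloct-6-en-1-ol | C[C@H](CO)CCC/C(C)=C/Cc1ccccc1 | intermediate
19 | [(2E,7S)-8-iodo-3,7-dimethyloct-2-en-1-yl]benzene | C[C@H](CI)CCC/C(C)=C/Cc1ccccc1 | intermediate
20 | acid chloride, [(2R)-2-methyl-5-oxo-2,5-dihydrofuran-2-yl]acetyl chloride | C[C@]1(CC(=O)Cl)OC(=O)C=C1 | intermediate (not isolated)
21 | alkylzinc iodide, [(2S,6E)-2,6-dimethyl-8-phenyloct-6-en-1-yl]zinc iodide | C[C@H](C[Zn]I)CCC/C(C)=C/Cc1ccccc1 | intermediate (not isolated)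
22 | (5R)-5-[(4S,8E)-4,8-dimethyl-2-oxo-10-phenyldec-8-en-1-yl]-5-methylfuran-2(5H)-one | C[C@]1(CC(=O)C[C@@H](C)CCC/C(C)=C/Cc2ccccc2)OC(=O)C=C1 | intermediate
23 | (5R)-5-[(4S,8E)-2-hydroperoxy-2-methoxy-4,8-dimethyl-10-phenyldec-8-en-1-yl]-5-methylfuran-2(5H)-one (both C2' epimers) | C[C@]1(CC(OC)(OO)C[C@@H](C)CCC/C(C)=C/Cc2ccccc2)OC(=O)C=C1 | intermediate
24 | (4aR,7aR)-3-methoxy-4a-methyl-3-[(2S,6E)-2,6-dimethyl-8-phenyloct-6-en-1-yl]-3,4,4a,7a-tetrahydrofuro[3,2-c][1,2]dioxin-6(7H)-one (cis-fused 1,2-dioxane/γ-lactone, both C3 epimers) | COC1(C[C@@H](C)CCC/C(C)=C/Cc3ccccc3)C[C@@]2(C)OC(=O)C[C@H]2OO1 | intermediate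
25 | peroxycarbenium triflate, (4aR,7aR)-4a-methyl-3-[(2S,6E)-2,6-dimethyl-8-phenyloct-6-en-1-yl]-6-oxo-4,4a,7,7a-tetrahydro-6H-furo[3,2-c][1,2]dioxin-2-ium trifluoromethanesulfonate | C1(C[C@@H](C)CCC/C(C)=C/Cc3ccccc3)C[C@@]2(C)OC(=O)C[C@H]2O[O+]=1.[O-]S(=O)(=O)C(F)(F)F | intermediate (not isolated)
26 | plakortolide G, (3R,4aR,7aR)-3,4a-dimethyl-3-[(2S,6E)-2,6-dimethyl-8-phenyloct-6-en-1-yl]-3,4,4a,7a-tetrahydrofuro[3,2-c][1,2]dioxin-6(7H)-one | C/C(=C\Cc1ccccc1)CCC[C@H](C)C[C@]1(C)C[C@@]2(C)OC(=O)C[C@H]2OO1 | target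

**Totals**
Total steps: 15. Longest linear sequence: 9 (steps 1–5 and 12–15; equally steps 6, 7, 9–15).

**Steps most likely to fail and their fallbacks**

Step 15 (the new reaction). The peroxycarbenium ion could lose a proton to a vinyl peroxide or undergo Hock/Criegee-type O–O heterolysis, Me2Zn could attack the O–O bond, and the facial selectivity rests on a model, not on precedent. The fallback uses known chemistry, sets out from ketone 22 and comes back at 26. Lombardo methylenation (Zn, CH2Br2, TiCl4) of 22 gives the methylidene butenolide F1. Isayama–Mukaiyama hydroperoxysilylation (Co(thd)2, O2, Et3SiH) of its 1,1-disubstituted alkene, stopped at partial conversion to spare the trisubstituted alkene, gives the tertiary triethylsilyl peroxide F2 as a roughly 1:1 pair of epimers. TBAF/AcOH releases the hydroperoxide F3, and Et2NH/CF3CH2OH closes it to 26 together with the 3-epimer F4, which is removed by chromatography. This costs about half the material but needs no new chemistry.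

Step 13. The ketone sits between a neopentyl-type CH2 and a β-branched CH2, so perketalisation may be slow or unfavourable, and the β-acyloxy ketone can eliminate. The fallback sets out from 22 and comes back at 23. The ketone is first ketalised under water-free conditions with HC(OMe)3/CSA/MeOH to the dimethyl ketal F5. One methoxy group is then exchanged for OOH with anhydrous ethereal H2O2 and catalytic CSA.

Step 12. The β-acyloxy acyl-palladium intermediate may decarbonylate and eliminate, or the zinc reagent may homocouple. The fallback sets out from aldehyde 7 and zinc reagent 21 (made from 19 as in step 12) and comes back at 22. MgCl2-promoted addition of 21 to aldehyde 7 gives the secondary alcohol F6 as both carbinol epimers, and Dess–Martin oxidation gives 22.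

**Further compounds**
F1 | step 15 | (5R)-5-[(4S,8E)-4,8-dimethyl-2-methylidene-10-phenyldec-8-en-1-yl]-5-methylfuran-2(5H)-one | C[C@]1(CC(=C)C[C@@H](C)CCC/C(C)=C/Cc2ccccc2)OC(=O)C=C1
F2 | step 15 | (5R)-5-{(4S,8E)-2,4,8-trimethyl-10-phenyl-2-[(triethylsilyl)peroxy]dec-8-en-1-yl}-5-methylfuran-2(5H)-one (both C2' epimers) | C[C@]1(CC(C)(OO[Si](CC)(CC)CC)C[C@@H](C)CCC/C(C)=C/Cc2ccccc2)OC(=O)C=C1
F3 | step 15 | (5R)-5-[(4S,8E)-2-hydroperoxy-2,4,8-trimethyl-10-phenyldec-8-en-1-yl]-5-methylfuran-2(5H)-one (both C2' epimers) | C[C@]1(CC(C)(OO)C[C@@H](C)CCC/C(C)=C/Cc2ccccc2)OC(=O)C=C1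
F4 | step 15 | 3-epimer of 26, (3S,4aR,7aR)-3,4a-dimethyl-3-[(2S,6E)-2,6-dimethyl-8-phenyloct-6-en-1-yl]-3,4,4a,7a-tetrahydrofuro[3,2-c][1,2]dioxin-6(7H)-one | C/C(=C\Cc1ccccc1)CCC[C@H](C)C[C@@]1(C)C[C@@]2(C)OC(=O)C[C@H]2OO1
F5 | step 13 | (5R)-5-[(4S,8E)-2,2-dimethoxy-4,8-dimethyl-10-phenyldec-8-en-1-yl]-5-methylfuran-2(5H)-one | C[C@]1(CC(OC)(OC)C[C@@H](C)CCC/C(C)=C/Cc2ccccc2)OC(=O)C=C1
F6 | step 12 | (5R)-5-[(4S,8E)-2-hydroxy-4,8-dimethyl-10-phenyldec-8-en-1-yl]-5-methylfuran-2(5H)-one (both C2' epimers) | C[C@]1(CC(O)C[C@@H](C)CCC/C(C)=C/Cc2ccccc2)OC(=O)C=C1
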